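**Retrosynthetic overview**
1. Target ⇐ chelation-controlled 5-O-demethylation of its 5-methyl ether, as the last step, with the prenyl group already in place and the 7-OMe untouched.
2. C ring (the only ring made, closed last through O1–C2) ⇐ acid-triggered MOM loss and cyclodehydration of a 2-(MOM-oxy)-1,3-diketone that already has the flavonol oxidation level, so no oxidant ever meets the prenyl olefin.
3. Diketone ⇐ intermolecular crossed Claisen condensation of an A-ring α-(MOM-oxy) ketone with methyl 4-(MOM-oxy)benzoate (B ring bought).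
4. Key strategy: the single MOM-protected oxygen of 3,5-dimethoxyphenol (the future O1) directs two successive ortho-lithiations, the first delivering the prenyl group (future C8), the second the acyl carbon (future C4 on C4a).
5. The O1/C8/C4a pattern is therefore fixed by construction: no O-prenyl ether, no Claisen–Cope shift, no chalcone/Algar–Flynn–Oyamada oxidation.

Assumption: the target has no stereocentre and no stereogenic double bond, so the achiral compound itself is the "single enantiomer"; intermediates 11 and 16 carry a transient stereocentre, are racemic, and lose it in steps 5 and 8. Reagents on the "Reagents that add atoms" line are bought and carry no number.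

**Route**

Step 1
Reactants: 1 3,5-dimethoxyphenol
Product: 2 1,3-dimethoxy-5-(methoxymethoxy)benzene
Conditions: MOMCl (1.3 equiv), i-Pr2NEt (1.5 equiv), CH2Cl2, 0 °C to rt
Reagents that add atoms: chloromethyl methyl ether (MOMCl), COCCl
Why: O-alkylation of the phenol (MOM acetal protection) installs the chelating, acid-labile group that directs both later ortho-lithiations.

Step 2
Reactants: 2 1,3-dimethoxy-5-(methoxymethoxy)benzene; 3 1-bromo-3-methylbut-2-ene (prenyl bromide)
Product: 6 1,5-dimethoxy-3-(methoxymethoxy)-2-(3-methylbut-2-en-1-yl)benzene, via aryllithium 4 (not isolated), via arylcopper 5 (not isolated)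
Conditions: n-BuLi (1.1 equiv), THF, 0 °C, 1 h; CuI (1.1 equiv), −40 °C; 3 (1.3 equiv), −78 °C to rt
Reagents that add atoms: none
Why: Directed ortho-metalation occurs at one of the two equivalent C–H sites flanked by OMOM and OMe (the better-chelating OMOM outcompetes the OMe/OMe site), and after Li-to-Cu transmetalation the arylcopper is allylated by prenyl bromide at its unhindered α-carbon (SN2, linear prenyl), placing the prenyl group next to the future O1.

Step 3
Reactants: 7 methyl 2-hydroxyacetate (methyl glycolate)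
Product: 8 methyl 2-(methoxymethoxy)acetate
Conditions: MOMCl (1.3 equiv), i-Pr2NEt (1.5 equiv), CH2Cl2, 0 °C to rt
Reagents that add atoms: chloromethyl methyl ether (MOMCl), COCCl
Why: MOM protection (O-alkylation to the acetal) masks the future 3-OH with a group that survives organolithiums and LiHMDS and falls in the same acid step as the aryl MOM ethers.

Step 4
Reactants: 8 methyl 2-(methoxymethoxy)acetate
Product: 9 N-methoxy-2-(methoxymethoxy)-N-methylacetamide
Conditions: MeNH(OMe)·HCl (1.5 equiv), i-PrMgCl (3.0 equiv), THF, −20 to 0 °C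
Reagents that add atoms: N,O-dimethylhydroxylamine hydrochloride, CNOC.Cl
Why: Weinreb amidation of the methyl ester by the chloromagnesium amide made in situ gives the amide that stops cleanly at the ketone stage in step 5.

Step 5
Reactants: 6 1,5-dimethoxy-3-(methoxymethoxy)-2-(3-methylbut-2-en-1-yl)benzene; 9 N-methoxy-2-(methoxymethoxy)-N-methylacetamide
Product: 12 1-[4,6-dimethoxy-2-(methoxymethoxy)-3-(3-methylbut-2-en-1-yl)phenyl]-2-(methoxymethoxy)ethan-1-one, via aryllithium 10 (not isolated), via tetrahedral lithium adduct 11 (not isolated)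
Conditions: n-BuLi (1.1 equiv), THF, 0 °C, 1 h; 9 (1.2 equiv), −78 to 0 °C; H2O quench
Reagents that add atoms: none
Why: The second directed ortho-metalation goes to the only remaining OMOM-flanked C–H (the prenyl group blocks the other ortho site and turns the MOM chain toward this one, and chelation-directed aryl deprotonation is kinetically faster than benzylic/allylic metalation), and the Weinreb ketone synthesis through the stable chelate 11 prevents over-addition.

Step 6
Reactants: 13 methyl 4-hydroxybenzoate
Product: 14 methyl 4-(methoxymethoxy)benzoate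
Conditions: MOMCl (1.3 equiv), i-Pr2NEt (1.5 equiv), CH2Cl2, 0 °C to rt
Reagents that add atoms: chloromethyl methyl ether (MOMCl), COCCl
Why: MOM protection of the phenol (O-alkylation) gives a non-enolisable B-ring ester whose protecting group is removed in step 8.

Step 7
Reactants: 12 1-[4,6-dimethoxy-2-(methoxymethoxy)-3-(3-methylbut-2-en-1-yl)phenyl]-2-(methoxymethoxy)ethan-1-one; 14 methyl 4-(methoxymethoxy)benzoate
Product: 16 1-[4,6-dimethoxy-2-(methoxymethoxy)-3-(3-methylbut-2-en-1-yl)phenyl]-2-(methoxymethoxy)-3-[4-(methoxymethoxy)phenyl]propane-1,3-dione, via lithium enolate 15 (not isolated)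
Conditions: LiHMDS (2.5 equiv), THF, −78 °C; 14 (1.2 equiv), −78 to 50 °C; AcOH quench
Reagents that add atoms: none
Why: Crossed Claisen condensation in which only 12 can enolise (chelated Z-enolate 15) and 14 is a non-enolisable acceptor gives C-acylation only and is made irreversible by deprotonation of the β-diketone by the second equivalent of base.

Step 8
Reactants: 16 1-[4,6-dimethoxy-2-(methoxymethoxy)-3-(3-methylbut-2-en-1-yl)phenyl]-2-(methoxymethoxy)-3-[4-(methoxymethoxy)phenyl]propane-1,3-dione
Product: 18 3-hydroxy-2-(4-hydroxyphenyl)-5,7-dimethoxy-8-(3-methylbut-2-en-1-yl)-4H-chromen-4-one, via 3-O-MOM flavone 17 (not isolated)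
Conditions: 3 M aq. HCl/MeOH (1:5), 50 °C, 1–2 h
Reagents that add atoms: none
Why: Acid cleaves the aryl MOM ethers first, the freed phenol adds to the B-ring carbonyl and water is lost (cyclodehydration of an o-hydroxyaryl 1,3-diketone, as in the second stage of a Baker–Venkataraman/Allan–Robinson flavone synthesis) to give 17 at the flavonol oxidation level, whose enol MOM ether then falls, and after ring closure the prenyl group has no free ortho-OH to cyclise onto.

Step 9
Reactants: 18 3-hydroxy-2-(4-hydroxyphenyl)-5,7-dimethoxy-8-(3-methylbut-2-en-1-yl)-4H-chromen-4-one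
Product: 19 3,5-dihydroxy-2-(4-hydroxyphenyl)-7-methoxy-8-(3-methylbut-2-en-1-yl)-4H-chromen-4-one (isoanhydroicaritin)
Conditions: MgI2·OEt2 (4 equiv), toluene, 80 °C; then 1 M HCl, 0 °C
Reagents that add atoms: none
Why: Chelation-controlled Lewis-acid demethylation, in which Mg(II) bridges the C4 carbonyl and the peri 5-OMe oxygen and iodide removes that methyl by SN2, leaves the unchelated 7-OMe and the olefin (no Brønsted acid present) untouched.

**Compound list**
1 | 3,5-dimethoxyphenol | COc1cc(O)cc(OC)c1 | starting material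
2 | 1,3-dimethoxy-5-(methoxymethoxy)benzene | COCOc1cc(OC)cc(OC)c1 | intermediate
3 | 1-bromo-3-methylbut-2-ene (prenyl bromide) | CC(C)=CCBr | starting material
4 | [2,4-dimethoxy-6-(methoxymethoxy)phenyl]lithium (in situ) | [Li]c1c(OC)cc(OC)cc1OCOC | intermediate
5 | [2,4-dimethoxy-6-(methoxymethoxy)phenyl]copper (in situ) | [Cu]c1c(OC)cc(OC)cc1OCOC | intermediate
6 | 1,5-dimethoxy-3-(methoxymethoxy)-2-(3-methylbut-2-en-1-yl)benzene | COCOc1cc(OC)cc(OC)c1CC=C(C)C | intermediate
7 | methyl 2-hydroxyacetate (methyl glycolate) | COC(=O)CO | starting material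
8 | methyl 2-(methoxymethoxy)acetate | COCOCC(=O)OC | intermediate
9 | N-methoxy-2-(methoxymethoxy)-N-methylacetamide | COCOCC(=O)N(C)OC | intermediate
10 | [2,4-dimethoxy-6-(methoxymethoxy)-5-(3-methylbut-2-en-1-yl)phenyl]lithium (in situ) | [Li]c1c(OC)cc(OC)c(CC=C(C)C)c1OCOC | intermediate
11 | lithium 1-aryl-1-[methoxy(methyl)amino]-2-(methoxymethoxy)ethan-1-olate, aryl as in 12 (in situ, racemic) | COCOCC(O[Li])(N(C)OC)c1c(OC)cc(OC)c(CC=C(C)C)c1OCOC | intermediate
12 | 1-[4,6-dimethoxy-2-(methoxymethoxy)-3-(3-methylbut-2-en-1-yl)phenyl]-2-(methoxymethoxy)ethan-1-one | COCOCC(=O)c1c(OC)cc(OC)c(CC=C(C)C)c1OCOC | intermediate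
13 | methyl 4-hydroxybenzoate | COC(=O)c1ccc(O)cc1 | starting material
14 | methyl 4-(methoxymethoxy)benzoate | COCOc1ccc(cc1)C(=O)OC | intermediate
15 | lithium (Z)-enolate of 12 (in situ) | COCO/C=C(\O[Li])c1c(OC)cc(OC)c(CC=C(C)C)c1OCOC | intermediate
16 | 1-[4,6-dimethoxy-2-(methoxymethoxy)-3-(3-methylbut-2-en-1-yl)phenyl]-2-(methoxymethoxy)-3-[4-(methoxymethoxy)phenyl]propane-1,3-dione (racemic at C2, largely enolised) | COCOC(C(=O)c1ccc(OCOC)cc1)C(=O)c1c(OC)cc(OC)c(CC=C(C)C)c1OCOC | intermediate
17 | 2-(4-hydroxyphenyl)-5,7-dimethoxy-3-(methoxymethoxy)-8-(3-methylbut-2-en-1-yl)-4H-chromen-4-one (in situ) | COCOc1c(-c2ccc(O)cc2)oc2c(CC=C(C)C)c(OC)cc(OC)c2c1=O | intermediate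
18 | 3-hydroxy-2-(4-hydroxyphenyl)-5,7-dimethoxy-8-(3-methylbut-2-en-1-yl)-4H-chromen-4-one | COc1cc(OC)c2c(=O)c(O)c(-c3ccc(O)cc3)oc2c1CC=C(C)C | intermediate
19 | 3,5-dihydroxy-2-(4-hydroxyphenyl)-7-methoxy-8-(3-methylbut-2-en-1-yl)-4H-chromen-4-one (isoanhydroicaritin) | COc1cc(O)c2c(=O)c(O)c(-c3ccc(O)cc3)oc2c1CC=C(C)C | target

**Step count**
Total steps: 9. Longest linear sequence: 6 (steps 1, 2, 5, 7, 8, 9; compounds 1 → 2 → 6 → 12 → 16 → 18 → 19).

**Three steps most likely to fail, with fallbacks**

Step 5 (second ortho-lithiation and acyl transfer). The hindered, di-ortho-substituted aryllithium may enolise or demethoxylate the Weinreb amide instead of adding to it. The fallback replaces acyl substitution by addition to an aldehyde followed by oxidation. It sets out from 6 (with ester 8 as the source of the two-carbon unit) and comes back at 12. Ester 8 is reduced with DIBAL-H (CH2Cl2, −78 °C) to 2-(methoxymethoxy)acetaldehyde F1. Aryllithium 10, made from 6 as before, is added to it at −78 °C to give 1-[4,6-dimethoxy-2-(methoxymethoxy)-3-(3-methylbut-2-en-1-yl)phenyl]-2-(methoxymethoxy)ethan-1-ol F2 (racemic). Dess–Martin periodinane (NaHCO3, CH2Cl2) then oxidises the benzylic alcohol to ketone 12 without touching the prenyl olefin.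

Step 7 (crossed Claisen condensation). The α-alkoxy enolate of a twisted 2,6-disubstituted aryl ketone may be too sluggish toward an electron-rich benzoate. The fallback is an aldol addition followed by oxidation. It sets out from 12 and comes back at 16. Enolate 15 (LiHMDS, THF, −78 °C) is treated with commercial 4-(methoxymethoxy)benzaldehyde (COCOc1ccc(C=O)cc1), a far better electrophile than the ester. This gives 1-[4,6-dimethoxy-2-(methoxymethoxy)-3-(3-methylbut-2-en-1-yl)phenyl]-3-hydroxy-2-(methoxymethoxy)-3-[4-(methoxymethoxy)phenyl]propan-1-one F3 as a mixture of racemic diastereomers. Dess–Martin oxidation converges all of them on diketone 16.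

Step 9 (5-O-demethylation next to a prenyl group and two free hydroxyls). If MgI2 is too slow, or the free 3-OH/4'-OH interfere, a protect–demethylate–deprotect detour is used. It sets out from 18 and comes back at 19. Ac2O/pyridine gives 4-[3-acetoxy-5,7-dimethoxy-8-(3-methylbut-2-en-1-yl)-4-oxo-4H-chromen-2-yl]phenyl acetate F4, which has no acidic OH, so a boron halide generates no HCl that could add to the olefin. BCl3 (1.5 equiv, CH2Cl2, −78 °C, NaHCO3/MeOH quench) cleaves only the chelated 5-OMe to give 4-[3-acetoxy-5-hydroxy-7-methoxy-8-(3-methylbut-2-en-1-yl)-4-oxo-4H-chromen-2-yl]phenyl acetate F5. K2CO3/MeOH at rt removes both acetates to give 19.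

**Further compounds**
F1 | step 5 | 2-(methoxymethoxy)acetaldehyde | COCOCC=O
F2 | step 5 | 1-[4,6-dimethoxy-2-(methoxymethoxy)-3-(3-methylbut-2-en-1-yl)phenyl]-2-(methoxymethoxy)ethan-1-ol (racemic) | COCOCC(O)c1c(OC)cc(OC)c(CC=C(C)C)c1OCOC
F3 | step 7 | 1-[4,6-dimethoxy-2-(methoxymethoxy)-3-(3-methylbut-2-en-1-yl)phenyl]-3-hydroxy-2-(methoxymethoxy)-3-[4-(methoxymethoxy)phenyl]propan-1-one (racemic diastereomer mixture) | COCOC(C(O)c1ccc(OCOC)cc1)C(=O)c1c(OC)cc(OC)c(CC=C(C)C)c1OCOC
F4 | step 9 | 4-[3-acetoxy-5,7-dimethoxy-8-(3-methylbut-2-en-1-yl)-4-oxo-4H-chromen-2-yl]phenyl acetate | COc1cc(OC)c2c(=O)c(OC(C)=O)c(-c3ccc(OC(C)=O)cc3)oc2c1CC=C(C)C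
F5 | step 9 | 4-[3-acetoxy-5-hydroxy-7-methoxy-8-(3-methylbut-2-en-1-yl)-4-oxo-4H-chromen-2-yl]phenyl acetate | COc1cc(O)c2c(=O)c(OC(C)=O)c(-c3ccc(OC(C)=O)cc3)oc2c1CC=C(C)C
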